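Every position of ring A except C8 is substituted: methoxy on C5, C6 and C7, the ring C oxygen on C8a, the C4 methylene on C4a. This pattern maps onto the four carbons of a squarate (C8a, C4a, C5, C6) plus a 1-methoxyvinyl unit (C7, C8), so the route rests on disconnecting C8–C8a. Heating a 2-alkyl-3,4-dimethoxy-4-(1-methoxyvinyl)cyclobutenone, whose alkyl group is the C4–C3–C2 chain bearing ring B and a silylated (R)-carbinol, opens the four-membered ring and recloses it as complete ring A in one operation. The quaternary oxygen is methylated beforehand, so C6–OMe is present and only the C8a phenol is released; it closes ring C with inversion to (2S).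

Key step: step 7

Abbreviation: TBS = tert-butyldimethylsilyl.
Remark: the quaternary ring carbon of the cyclobutenone intermediates forms as a mixture of epimers. It is drawn without configuration because it becomes sp2 again later.
Remark: the sense of induction in step 1 is assigned by analogy with ethyl benzoylacetate, where the (S)-configured atropisomeric diphosphine gives the (R)-alcohol.
Remark: the tertiary alkoxide from the second addition is methylated, not protonated. A free dimethoxyhydroquinone would be air-sensitive, could be dehydrogenated by the azodicarboxylate of the Mitsunobu step, and would need its own methylation step.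

Step 1
Reactants: 1 ethyl 3-(3,4-dimethoxyphenyl)-3-oxopropanoate
Product: 2 ethyl (3R)-3-(3,4-dimethoxyphenyl)-3-hydroxypropanoate
Conditions: H2 (20 bar), [RuCl(p-cymene)((S)-SEGPHOS)]Cl (0.5 mol %), EtOH, 50 °C
Reagents that add atoms: none
Why: Noyori asymmetric hydrogenation of a β-keto ester, in which chelation of ketone and ester to the chiral ruthenium diphosphine exposes one carbonyl face, so the (S)-ligand should set the (R)-carbinol that later becomes C2.

Step 2
Reactants: 2 ethyl (3R)-3-(3,4-dimethoxyphenyl)-3-hydroxypropanoate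
Product: 3 ethyl (3R)-3-[(TBS)oxy]-3-(3,4-dimethoxyphenyl)propanoate
Conditions: TBSCl, imidazole, DMF, rt
Reagents that add atoms: tert-butyldimethylsilyl chloride, CC(C)(C)[Si](C)(C)Cl
Why: Imidazole-promoted silylation of a secondary alcohol, which masks the carbinol against the organolithium steps and breaks no bond at the stereocentre.

Step 3
Reactants: 3 ethyl (3R)-3-[(TBS)oxy]-3-(3,4-dimethoxyphenyl)propanoate
Product: 4 (3R)-3-[(TBS)oxy]-3-(3,4-dimethoxyphenyl)propan-1-ol
Conditions: DIBAL-H (2.5 equiv), CH2Cl2, −78 to 0 °C; aqueous work-up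
Reagents that add atoms: none
Why: Hydride reduction of an ester to the primary alcohol with a non-basic aluminium hydride in CH2Cl2, which avoids secondary-to-primary silyl migration and leaves the benzylic C–O bond alone.

Step 4
Reactants: 4 (3R)-3-[(TBS)oxy]-3-(3,4-dimethoxyphenyl)propan-1-ol
Product: 5 tert-butyl{[(1R)-1-(3,4-dimethoxyphenyl)-3-iodopropyl]oxy}dimethylsilane
Conditions: I2, PPh3, imidazole, CH2Cl2, 0 °C to rt
Reagents that add atoms: iodine, II
Why: Appel-type iodination, in which the primary alkoxyphosphonium ion is displaced by iodide in an SN2 reaction remote from the stereocentre under buffered conditions that the silyl ether tolerates.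

Step 5
Reactants: 5 tert-butyl{[(1R)-1-(3,4-dimethoxyphenyl)-3-iodopropyl]oxy}dimethylsilane; 6 dimethyl squarate
Product: 10 3-{(3R)-3-[(TBS)oxy]-3-(3,4-dimethoxyphenyl)propyl}-4-methoxycyclobut-3-ene-1,2-dione, via alkyllithium 7 (not isolated), via lithium alkoxide adduct 8 (not isolated), via tertiary trifluoroacetate 9 (not isolated)
Conditions: t-BuLi (2.1 equiv), Et2O/pentane, −78 °C; cannulated into 6, THF, −78 °C; (CF3CO)2O, −78 °C; aq NH4Cl, to rt
Reagents that add atoms: water, O
Why: Iodine–lithium exchange and 1,2-addition to one of the two equivalent squarate carbonyls, after which trifluoroacetylation makes the tertiary oxygen a leaving group, so aqueous work-up completes the vinylogous hydrolysis to the cyclobutenedione without mineral acid and spares the acid-labile benzylic silyl ether.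

Step 6
Reactants: 10 3-{(3R)-3-[(TBS)oxy]-3-(3,4-dimethoxyphenyl)propyl}-4-methoxycyclobut-3-ene-1,2-dione; 11 methyl vinyl ether
Product: 14 2-{(3R)-3-[(TBS)oxy]-3-(3,4-dimethoxyphenyl)propyl}-3,4-dimethoxy-4-(1-methoxyethenyl)cyclobut-2-en-1-one, via 1-methoxyvinyllithium 12 (not isolated), via lithium alkoxide 13 (not isolated)
Conditions: 11, t-BuLi, THF, −78 to 0 °C; then 10, THF, −78 °C; MeOTf, −78 to −20 °C; aq NaHCO3
Reagents that add atoms: methyl trifluoromethanesulfonate, COS(=O)(=O)C(F)(F)F
Why: Regioselective 1,2-addition of an alkenyllithium to a 3-alkyl-4-alkoxycyclobutenedione, in which the ketone-like carbonyl beside the methoxy-bearing alkene carbon reacts ahead of the vinylogous-ester carbonyl beside the alkyl-bearing carbon, followed by O-methylation of the tertiary alkoxide in the same flask to install the future C6 methoxy group; the new ring stereocentre is uncontrolled and is destroyed in step 7.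

Step 7
Reactants: 14 2-{(3R)-3-[(TBS)oxy]-3-(3,4-dimethoxyphenyl)propyl}-3,4-dimethoxy-4-(1-methoxyethenyl)cyclobut-2-en-1-one
Product: 17 2-{(3R)-3-[(TBS)oxy]-3-(3,4-dimethoxyphenyl)propyl}-3,4,5-trimethoxyphenol, via dienylketene 15 (not isolated), via cyclohexadienone 16 (not isolated)
Conditions: toluene (degassed, 0.02 M), 110 °C, argon, base-washed glassware
Reagents that add atoms: none
Why: Heat breaks the bond between the carbonyl carbon and the quaternary carbon of 14 in a conrotatory 4π electrocyclic opening, with the quaternary methoxy donor rotating outward and the 1-methoxyvinyl group inward, to give (Z)-dienylketene 15. The ketene carbon then bonds to the terminal vinyl CH2 in a thermally allowed disrotatory 6π electrocyclisation that closes the six-membered carbocycle (new bond C8–C8a), and dienone 16 enolises irreversibly to phenol 17. This is the Moore rearrangement of a 4-alkenylcyclobutenone, run here on the O-methyl ether so that a monoprotected hydroquinone results. No stereocentre is created, both epimers of 14 converge because the quaternary carbon becomes sp2, and the neutral medium leaves the (R)-silyloxy centre untouched. The selectivity needed is torquoselectivity, which the strong outward preference of an alkoxy donor secures, and a ketene from the wrong rotation can only reclose to 14 because no hydroxyl is present to trap it as a butenolide. The atom mapping is carbonyl carbon to C8a, alkyl-bearing carbon to C4a, methoxy-bearing alkene carbon to C5, quaternary carbon to C6, inner vinyl carbon to C7 and CH2 to C8, so the regiochemistry is already decided in steps 5 and 6.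

Step 8
Reactants: 17 2-{(3R)-3-[(TBS)oxy]-3-(3,4-dimethoxyphenyl)propyl}-3,4,5-trimethoxyphenol
Product: 18 2-[(3R)-3-(3,4-dimethoxyphenyl)-3-hydroxypropyl]-3,4,5-trimethoxyphenol
Conditions: TBAF, AcOH, THF, 0 °C to rt
Reagents that add atoms: none
Why: Fluoride-induced desilylation driven by Si–F bond formation, with acetic acid buffering to keep the electron-rich phenol protonated; only the O–Si bond breaks, so the (R) configuration is kept.

Step 9
Reactants: 18 2-[(3R)-3-(3,4-dimethoxyphenyl)-3-hydroxypropyl]-3,4,5-trimethoxyphenol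
Product: 19 (2S)-2-(3,4-dimethoxyphenyl)-5,6,7-trimethoxy-3,4-dihydro-2H-chromene
Conditions: PPh3, then DIAD dropwise, toluene (0.01 M), 0 °C
Reagents that add atoms: none
Why: Intramolecular Mitsunobu etherification, in which the secondary alcohol is activated as its alkoxyphosphonium ion and displaced by the only phenol present (C8a–OH) in a 6-exo-tet SN2 closure of ring C, inverting the (R)-carbinol to (2S); low temperature, dilution and a non-polar solvent disfavour ionisation of the electron-rich benzylic centre.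

Step 10
Reactants: 19 (2S)-2-(3,4-dimethoxyphenyl)-5,6,7-trimethoxy-3,4-dihydro-2H-chromene
Product: 20 (2S,4RS)-2-(3,4-dimethoxyphenyl)-5,6,7-trimethoxy-3,4-dihydro-2H-chromen-4-ol
Conditions: DDQ (1.1 equiv), CH2Cl2/aqueous pH 7 phosphate buffer (10:1), 0 °C
Reagents that add atoms: water, O
Why: Benzylic oxidation by hydride abstraction, the reaction type used for C4 functionalisation of O-alkylated flavans and flavan-3-ols, in which DDQ takes hydride from C4 because that cation is stabilised by O1 and by the C5 and C7 methoxy groups of ring A and water then captures it; C2 is not involved, and the uncontrolled C4 centre is removed in step 11.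

Step 11
Reactants: 20 (2S,4RS)-2-(3,4-dimethoxyphenyl)-5,6,7-trimethoxy-3,4-dihydro-2H-chromen-4-ol
Product: 21 (2S)-5,6,7,3',4'-pentamethoxyflavanone
Conditions: Dess–Martin periodinane, NaHCO3, CH2Cl2, 0 °C to rt
Reagents that add atoms: none
Why: Dess–Martin oxidation of a secondary benzylic alcohol under buffered, near-neutral conditions, which removes the C4 stereocentre and avoids the base-induced ring opening to the chalcone that would racemise C2.

Compound list
1 | ethyl 3-(3,4-dimethoxyphenyl)-3-oxopropanoate | CCOC(=O)CC(=O)c1ccc(OC)c(OC)c1 | starting material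
2 | ethyl (3R)-3-(3,4-dimethoxyphenyl)-3-hydroxypropanoate | COc1ccc([C@H](O)CC(=O)OCC)cc1OC | intermediate
3 | ethyl (3R)-3-[(TBS)oxy]-3-(3,4-dimethoxyphenyl)propanoate | COc1ccc([C@H](O[Si](C)(C)C(C)(C)C)CC(=O)OCC)cc1OC | intermediate
4 | (3R)-3-[(TBS)oxy]-3-(3,4-dimethoxyphenyl)propan-1-ol | COc1ccc([C@H](O[Si](C)(C)C(C)(C)C)CCO)cc1OC | intermediate
5 | tert-butyl{[(1R)-1-(3,4-dimethoxyphenyl)-3-iodopropyl]oxy}dimethylsilane | COc1ccc([C@H](O[Si](C)(C)C(C)(C)C)CCI)cc1OC | intermediate
6 | dimethyl squarate (3,4-dimethoxycyclobut-3-ene-1,2-dione) | COC1=C(OC)C(=O)C1=O | starting material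
7 | {(3R)-3-[(TBS)oxy]-3-(3,4-dimethoxyphenyl)propyl}lithium | COc1ccc([C@H](O[Si](C)(C)C(C)(C)C)CC[Li])cc1OC | intermediate
8 | lithium 1-{(3R)-3-[(TBS)oxy]-3-(3,4-dimethoxyphenyl)propyl}-2,3-dimethoxy-4-oxocyclobut-2-en-1-olate (both epimers at the ring carbon) | COc1ccc([C@H](O[Si](C)(C)C(C)(C)C)CCC2(O[Li])C(OC)=C(OC)C2=O)cc1OC | intermediate
9 | 1-{(3R)-3-[(TBS)oxy]-3-(3,4-dimethoxyphenyl)propyl}-2,3-dimethoxy-4-oxocyclobut-2-en-1-yl trifluoroacetate (both epimers at the ring carbon) | COc1ccc([C@H](O[Si](C)(C)C(C)(C)C)CCC2(OC(=O)C(F)(F)F)C(OC)=C(OC)C2=O)cc1OC | intermediate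
10 | 3-{(3R)-3-[(TBS)oxy]-3-(3,4-dimethoxyphenyl)propyl}-4-methoxycyclobut-3-ene-1,2-dione | COc1ccc([C@H](O[Si](C)(C)C(C)(C)C)CCC2=C(OC)C(=O)C2=O)cc1OC | intermediate
11 | methyl vinyl ether | COC=C | starting material
12 | (1-methoxyethenyl)lithium | COC(=C)[Li] | intermediate
13 | lithium 3-{(3R)-3-[(TBS)oxy]-3-(3,4-dimethoxyphenyl)propyl}-2-methoxy-1-(1-methoxyethenyl)-4-oxocyclobut-2-en-1-olate (both epimers at the ring carbon) | COc1ccc([C@H](O[Si](C)(C)C(C)(C)C)CCC2=C(OC)C(O[Li])(C(=C)OC)C2=O)cc1OC | intermediate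
14 | 2-{(3R)-3-[(TBS)oxy]-3-(3,4-dimethoxyphenyl)propyl}-3,4-dimethoxy-4-(1-methoxyethenyl)cyclobut-2-en-1-one (both epimers at the ring carbon) | COc1ccc([C@H](O[Si](C)(C)C(C)(C)C)CCC2=C(OC)C(OC)(C(=C)OC)C2=O)cc1OC | intermediate
15 | (3Z)-2-{(3R)-3-[(TBS)oxy]-3-(3,4-dimethoxyphenyl)propyl}-3,4,5-trimethoxyhexa-1,3,5-trien-1-one | COc1ccc([C@H](O[Si](C)(C)C(C)(C)C)CCC(=C=O)/C(OC)=C(OC)\C(=C)OC)cc1OC | intermediate
16 | 2-{(3R)-3-[(TBS)oxy]-3-(3,4-dimethoxyphenyl)propyl}-3,4,5-trimethoxycyclohexa-2,4-dien-1-one | COc1ccc([C@H](O[Si](C)(C)C(C)(C)C)CCC2=C(OC)C(OC)=C(OC)CC2=O)cc1OC | intermediate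
17 | 2-{(3R)-3-[(TBS)oxy]-3-(3,4-dimethoxyphenyl)propyl}-3,4,5-trimethoxyphenol | COc1ccc([C@H](O[Si](C)(C)C(C)(C)C)CCc2c(O)cc(OC)c(OC)c2OC)cc1OC | intermediate
18 | 2-[(3R)-3-(3,4-dimethoxyphenyl)-3-hydroxypropyl]-3,4,5-trimethoxyphenol | COc1ccc([C@H](O)CCc2c(O)cc(OC)c(OC)c2OC)cc1OC | intermediate
19 | (2S)-2-(3,4-dimethoxyphenyl)-5,6,7-trimethoxy-3,4-dihydro-2H-chromene | COc1ccc([C@@H]2CCc3c(cc(OC)c(OC)c3OC)O2)cc1OC | intermediate
20 | (2S,4RS)-2-(3,4-dimethoxyphenyl)-5,6,7-trimethoxy-3,4-dihydro-2H-chromen-4-ol (both epimers at C4) | COc1ccc([C@@H]2CC(O)c3c(cc(OC)c(OC)c3OC)O2)cc1OC | intermediate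
21 | (2S)-2-(3,4-dimethoxyphenyl)-5,6,7-trimethoxy-2,3-dihydro-4H-chromen-4-one, (2S)-5,6,7,3',4'-pentamethoxyflavanone | COc1ccc([C@@H]2CC(=O)c3c(cc(OC)c(OC)c3OC)O2)cc1OC | target

Total step count: 11. Longest linear sequence: 11 steps (1 to 21); 6 and 11 enter as purchased building blocks.

Steps most likely to fail

Step 7.
- **What may go wrong:** the enol ether may be lost through traces of acid before the ring opens. The ketene may be captured or may dimerise before it cyclises. Inward rotation of the vinyl group may be insufficient.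
- **Fallback:** ring A is taken from an intact arene and joined to the chain by sp3–sp2 cross-coupling. The fallback sets out from iodide 5 and comes back at diol 18.
- **Route:** commercial 3,4,5-trimethoxyphenol is monobrominated (NBS, CH2Cl2, −78 to 0 °C) to 2-bromo-3,4,5-trimethoxyphenol F1. Silylation (TBSCl, imidazole, DMF) gives tert-butyl(2-bromo-3,4,5-trimethoxyphenoxy)dimethylsilane F2. Iodide 5 is converted with zinc dust and LiCl in THF into {(3R)-3-[(TBS)oxy]-3-(3,4-dimethoxyphenyl)propyl}zinc iodide F3. Negishi coupling of F3 with F2 (Pd(OAc)2, SPhos, THF, 50 °C) should give the bis-silyl ether of 18 F4. TBAF buffered with AcOH removes both silyl groups to deliver 18.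

Step 10.
- **What may go wrong:** hydride abstraction at C2 may compete with C4. Proton loss from the C4 cation may be followed by further dehydrogenation. Both processes consume material and erode the configuration at C2.
- **Fallback:** C4 is brought in at the ketone level, masked as a dithiane, so no C–H oxidation is needed and the same benzannulation is kept. The fallback sets out from ester 3 and comes back at 21.
- **Chain and dione:** DIBAL-H (1 equiv, toluene, −78 °C) should stop at (3R)-3-[(TBS)oxy]-3-(3,4-dimethoxyphenyl)propanal F5. Propane-1,3-dithiol with MgBr2·OEt2 in Et2O gives 2-{(2R)-2-[(TBS)oxy]-2-(3,4-dimethoxyphenyl)ethyl}-1,3-dithiane F6. Corey–Seebach lithiation (t-BuLi, THF/HMPA, −78 °C) gives the 2-lithiodithiane F7. This is added to 6 and treated with (CF3CO)2O as in step 5 to give the dithianyl cyclobutenedione F8.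
- **Benzannulation and end game:** addition of 12 and one equivalent of MeOTf at −78 °C, so that the alkoxide outcompetes sulfur, gives the dithianyl cyclobutenone F9. Thermolysis as in step 7 gives the dithianyl phenol F10. Buffered TBAF gives the dithianyl diol F11, and Mitsunobu closure as in step 9 gives the spiro dithioketal of the flavanone F12. MeI and CaCO3 in aqueous MeCN unmask 21 under neutral conditions.

Step 9.
- **What may go wrong:** the electron-rich benzylic alkoxyphosphonium ion may ionise, so that substitution proceeds partly without inversion and enantiomeric purity is lost.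
- **Fallback:** enantiomeric purity is secured by catalyst-controlled kinetic resolution at the ketone stage instead of by stereospecific substitution alone. The fallback sets out from flavan 19 of eroded purity, which is taken through steps 10 and 11 unchanged, and comes back at 21.
- **Route:** Noyori–Ikariya transfer hydrogenation with Cp*RhCl[(R,R)-TsDPEN] in HCO2H/Et3N and EtOAc at rt should reduce the minor (2R)-ketone faster. Hydride arrives anti to the aryl group, giving (2R,4R)-2-(3,4-dimethoxyphenyl)-5,6,7-trimethoxy-3,4-dihydro-2H-chromen-4-ol F13. This alcohol is separated by chromatography from unreacted 21.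

Further compounds
F1 | step 7 | 2-bromo-3,4,5-trimethoxyphenol | COc1cc(O)c(Br)c(OC)c1OC
F2 | step 7 | tert-butyl(2-bromo-3,4,5-trimethoxyphenoxy)dimethylsilane | COc1cc(O[Si](C)(C)C(C)(C)C)c(Br)c(OC)c1OC
F3 | step 7 | {(3R)-3-[(TBS)oxy]-3-(3,4-dimethoxyphenyl)propyl}zinc iodide | COc1ccc([C@H](O[Si](C)(C)C(C)(C)C)CC[Zn]I)cc1OC
F4 | step 7 | tert-butyl(2-{(3R)-3-[(TBS)oxy]-3-(3,4-dimethoxyphenyl)propyl}-3,4,5-trimethoxyphenoxy)dimethylsilane | COc1ccc([C@H](O[Si](C)(C)C(C)(C)C)CCc2c(O[Si](C)(C)C(C)(C)C)cc(OC)c(OC)c2OC)cc1OC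
F5 | step 10 | (3R)-3-[(TBS)oxy]-3-(3,4-dimethoxyphenyl)propanal | COc1ccc([C@H](O[Si](C)(C)C(C)(C)C)CC=O)cc1OC
F6 | step 10 | 2-{(2R)-2-[(TBS)oxy]-2-(3,4-dimethoxyphenyl)ethyl}-1,3-dithiane | COc1ccc([C@H](O[Si](C)(C)C(C)(C)C)CC2SCCCS2)cc1OC
F7 | step 10 | 2-{(2R)-2-[(TBS)oxy]-2-(3,4-dimethoxyphenyl)ethyl}-2-lithio-1,3-dithiane | COc1ccc([C@H](O[Si](C)(C)C(C)(C)C)CC2([Li])SCCCS2)cc1OC
F8 | step 10 | 3-(2-{(2R)-2-[(TBS)oxy]-2-(3,4-dimethoxyphenyl)ethyl}-1,3-dithian-2-yl)-4-methoxycyclobut-3-ene-1,2-dione | COc1ccc([C@H](O[Si](C)(C)C(C)(C)C)CC2(SCCCS2)C3=C(OC)C(=O)C3=O)cc1OC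
F9 | step 10 | 2-(2-{(2R)-2-[(TBS)oxy]-2-(3,4-dimethoxyphenyl)ethyl}-1,3-dithian-2-yl)-3,4-dimethoxy-4-(1-methoxyethenyl)cyclobut-2-en-1-one (both epimers at the ring carbon) | COc1ccc([C@H](O[Si](C)(C)C(C)(C)C)CC2(SCCCS2)C3=C(OC)C(OC)(C(=C)OC)C3=O)cc1OC
F10 | step 10 | 2-(2-{(2R)-2-[(TBS)oxy]-2-(3,4-dimethoxyphenyl)ethyl}-1,3-dithian-2-yl)-3,4,5-trimethoxyphenol | COc1ccc([C@H](O[Si](C)(C)C(C)(C)C)CC2(SCCCS2)c3c(O)cc(OC)c(OC)c3OC)cc1OC
F11 | step 10 | 2-{2-[(2R)-2-(3,4-dimethoxyphenyl)-2-hydroxyethyl]-1,3-dithian-2-yl}-3,4,5-trimethoxyphenol | COc1ccc([C@H](O)CC2(SCCCS2)c3c(O)cc(OC)c(OC)c3OC)cc1OC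
F12 | step 10 | (2S)-2-(3,4-dimethoxyphenyl)-5,6,7-trimethoxy-2,3-dihydrospiro[chromene-4,2'-[1,3]dithiane] | COc1ccc([C@@H]2CC3(SCCCS3)c4c(cc(OC)c(OC)c4OC)O2)cc1OC
F13 | step 9 | (2R,4R)-2-(3,4-dimethoxyphenyl)-5,6,7-trimethoxy-3,4-dihydro-2H-chromen-4-ol | COc1ccc([C@H]2C[C@@H](O)c3c(cc(OC)c(OC)c3OC)O2)cc1OC
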